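Everything depends on forming the C5–C6 bond last. In germacrane numbering the future tiglate carbon C6 is a carbinol flanked on one side by the C4=C5 double bond (ring bonds cis) and on the other by C7 of the trans-fused γ-lactone (C7–C11–C12–O–C8). A C5 alkenylchromium and a C6 formyl group are therefore joined in one operation that creates the C5–C6 bond, the ten-membered carbocycle C1–C10 and the C6 stereocentre. The substrate, 27, is a trans-4,5-disubstituted butyrolactone with the aldehyde on C7 and, on C8, the C9–C5 chain containing the C1=C10 alkene and ending in an (E)-iodoalkene; C14–OH and C15–OH are silyl-protected and C13 is absent.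

Key step: step 18

Assumption: the C14 and C15 oxygens are carried as tert-butyldiphenylsilyl ethers so that a primary tert-butyldimethylsilyl ether on C8–O can be cleaved selectively, and 1, 2, 4, 10, 11, 18, 19, 30 and 34 are taken as commercial; the target was checked as 6R,7R,8S with a trans lactone and both ring alkenes ring-cis (CIP E,E), and the CIP label of C7 changes with the group on C6 although its configuration does not.

Step 1
Reactants: 1 diethyl malonate; 2 2-(2-bromoethyl)-1,3-dioxolane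
Product: 3 diethyl 2-[2-(1,3-dioxolan-2-yl)ethyl]malonate
Conditions: NaH, THF/DMF, 0 → 60 °C (1 in excess)
Reagents that add atoms: none
Why: Malonic ester alkylation (SN2 at the primary bromide) should give the monoalkyl malonate that holds C15, C4, C3, C2 and C1, with C1 masked as a base-stable acetal.

Step 2
Reactants: 3 diethyl 2-[2-(1,3-dioxolan-2-yl)ethyl]malonate; 4 iodoform
Product: 5 diethyl 2-(diiodomethyl)-2-[2-(1,3-dioxolan-2-yl)ethyl]malonate
Conditions: NaH, Et2O, reflux; then CHI3, reflux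
Reagents that add atoms: none
Why: C-Diiodomethylation of the malonate enolate by iodoform (capture of diiodocarbene and proton transfer), a known route to 2-(diiodomethyl)malonates, should attach the future C5.

Step 3
Reactants: 5 diethyl 2-(diiodomethyl)-2-[2-(1,3-dioxolan-2-yl)ethyl]malonate
Product: 6 (E)-4-(1,3-dioxolan-2-yl)-2-(iodomethylene)butanoic acid
Conditions: KOH, EtOH/H2O, reflux; then 1 M HCl to pH 3–4, 0 °C
Reagents that add atoms: potassium hydroxide, [K+].[OH-]
Why: Saponification and decarboxylative elimination of iodide (Grob-type fragmentation) should give the 3-iodoacrylic acid with the carboxylate trans to iodine, as known for 2-alkyl analogues, so that iodine is cis to the C3 chain as the ring-cis C4=C5 bond requires.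

Step 4
Reactants: 6 (E)-4-(1,3-dioxolan-2-yl)-2-(iodomethylene)butanoic acid
Product: 7 (E)-4-(1,3-dioxolan-2-yl)-2-(iodomethylene)butan-1-ol
Conditions: LiAlH4, Et2O, 0 °C
Reagents that add atoms: none
Why: Hydride reduction of the carboxylic acid to the primary allylic alcohol (C15–OH) is known to spare the C–I bond and the geometry of 3-iodoacrylic acids at 0 °C.

Step 5
Reactants: 7 (E)-4-(1,3-dioxolan-2-yl)-2-(iodomethylene)butan-1-ol
Product: 8 tert-butyl{[(E)-4-(1,3-dioxolan-2-yl)-2-(iodomethylene)butyl]oxy}diphenylsilane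
Conditions: TBDPSCl, imidazole, CH2Cl2, rt
Reagents that add atoms: tert-butyl(chloro)diphenylsilane, CC(C)(C)[Si](Cl)(c1ccccc1)c1ccccc1
Why: Silylation of the primary alcohol installs an acid-stable ether that should outlast the later acetal hydrolysis and the selective cleavage of the tert-butyldimethylsilyl ether.

Step 6
Reactants: 8 tert-butyl{[(E)-4-(1,3-dioxolan-2-yl)-2-(iodomethylene)butyl]oxy}diphenylsilane
Product: 9 (E)-4-{[(tert-butyldiphenylsilyl)oxy]methyl}-5-iodopent-4-enal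
Conditions: 2 M HCl, THF, rt
Reagents that add atoms: water, O
Why: Acid-catalysed acetal hydrolysis should free the C1 aldehyde, the iodoalkene and the tert-butyldiphenylsilyl ether being stable to dilute acid.

Step 7
Reactants: 10 triethyl phosphonoacetate; 11 (2-bromoethoxy)(tert-butyl)dimethylsilane
Product: 12 ethyl 4-[(tert-butyldimethylsilyl)oxy]-2-(diethoxyphosphoryl)butanoate
Conditions: NaH, DMF, 0 → 60 °C, Bu4NI (cat.)
Reagents that add atoms: none
Why: C-Alkylation of the phosphonoacetate anion (SN2) should give the α-branched phosphonate that carries C14, C10, C9 and a protected C8–OH.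

Step 8
Reactants: 9 (E)-4-{[(tert-butyldiphenylsilyl)oxy]methyl}-5-iodopent-4-enal; 12 ethyl 4-[(tert-butyldimethylsilyl)oxy]-2-(diethoxyphosphoryl)butanoate
Product: 13 ethyl (2E,6E)-2-{2-[(tert-butyldimethylsilyl)oxy]ethyl}-6-{[(tert-butyldiphenylsilyl)oxy]methyl}-7-iodohepta-2,6-dienoate
Conditions: NaH, THF, 0 °C → rt
Reagents that add atoms: none
Why: Horner–Wadsworth–Emmons olefination under equilibrating conditions should give the (E)-enoate, in which the ester carbon C14 is trans to C2 and C9 is cis to C2, which is the ring-cis C1=C10 geometry.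

Step 9
Reactants: 13 ethyl (2E,6E)-2-{2-[(tert-butyldimethylsilyl)oxy]ethyl}-6-{[(tert-butyldiphenylsilyl)oxy]methyl}-7-iodohepta-2,6-dienoate
Product: 14 (2E,6E)-2-{2-[(tert-butyldimethylsilyl)oxy]ethyl}-6-{[(tert-butyldiphenylsilyl)oxy]methyl}-7-iodohepta-2,6-dien-1-ol
Conditions: i-Bu2AlH, CH2Cl2, −78 °C
Reagents that add atoms: none
Why: 1,2-Reduction of the enoate by the aluminium hydride should give the C14 allylic alcohol without touching the iodoalkene or the silyl ethers.

Step 10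
Reactants: 14 (2E,6E)-2-{2-[(tert-butyldimethylsilyl)oxy]ethyl}-6-{[(tert-butyldiphenylsilyl)oxy]methyl}-7-iodohepta-2,6-dien-1-ol
Product: 15 (3E,7E)-1-[(tert-butyldimethylsilyl)oxy]-3,7-bis{[(tert-butyldiphenylsilyl)oxy]methyl}-8-iodoocta-3,7-diene
Conditions: TBDPSCl, imidazole, CH2Cl2, rt
Reagents that add atoms: tert-butyl(chloro)diphenylsilane, CC(C)(C)[Si](Cl)(c1ccccc1)c1ccccc1
Why: Silylation gives C14–O the same robust ether as C15–O, which leaves the C8 oxygen as the only acid-labile silyl ether.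

Step 11
Reactants: 15 (3E,7E)-1-[(tert-butyldimethylsilyl)oxy]-3,7-bis{[(tert-butyldiphenylsilyl)oxy]methyl}-8-iodoocta-3,7-diene
Product: 16 (3E,7E)-3,7-bis{[(tert-butyldiphenylsilyl)oxy]methyl}-8-iodoocta-3,7-dien-1-ol
Conditions: PPTS, EtOH, rt
Reagents that add atoms: none
Why: Acid-catalysed ethanolysis cleaves a primary tert-butyldimethylsilyl ether far faster than primary tert-butyldiphenylsilyl ethers, so only C8–OH should be freed.

Step 12
Reactants: 16 (3E,7E)-3,7-bis{[(tert-butyldiphenylsilyl)oxy]methyl}-8-iodoocta-3,7-dien-1-ol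
Product: 17 (3E,7E)-3,7-bis{[(tert-butyldiphenylsilyl)oxy]methyl}-8-iodoocta-3,7-dienal
Conditions: Dess–Martin periodinane, NaHCO3, CH2Cl2, 0 °C; used at once
Reagents that add atoms: none
Why: Dess–Martin oxidation under buffered, non-enolising conditions should give the β,γ-unsaturated C8 aldehyde without moving the C1=C10 bond into conjugation.

Step 13
Reactants: 18 (R)-4-benzyl-2-oxazolidinone; 19 methyl 4-chloro-4-oxobutanoate
Product: 20 methyl 4-[(4R)-4-benzyl-2-oxo-1,3-oxazolidin-3-yl]-4-oxobutanoate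
Conditions: n-BuLi, THF, −78 °C; then 19, −78 → 0 °C
Reagents that add atoms: none
Why: N-Acylation of the lithiated oxazolidinone by the acid chloride should give the succinyl imide that holds C6, C7, C11 and C12.

Step 14
Reactants: 20 methyl 4-[(4R)-4-benzyl-2-oxo-1,3-oxazolidin-3-yl]-4-oxobutanoate; 17 (3E,7E)-3,7-bis{[(tert-butyldiphenylsilyl)oxy]methyl}-8-iodoocta-3,7-dienal
Product: 23 (4R)-4-benzyl-3-{[(2S,3R)-2-[(2E,6E)-2,6-bis{[(tert-butyldiphenylsilyl)oxy]methyl}-7-iodohepta-2,6-dien-1-yl]-5-oxooxolan-3-yl]carbonyl}-1,3-oxazolidin-2-one, via Z-boron enolate 21 (not isolated), via syn-aldol hydroxy ester 22 (not isolated)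
Conditions: Bu2BOTf, i-Pr2NEt, CH2Cl2, 0 °C; 17, −78 → 0 °C; pH 7 phosphate buffer, MeOH, H2O2, 0 °C; crude, PPTS (cat.), PhMe, 50 °C
Reagents that add atoms: none
Why: Evans syn-aldol reaction through the Z-boron enolate and a Zimmerman–Traxler chair, in which the aldehyde adds to the enolate face away from the benzyl group of the R auxiliary, should set 7R and 8S, and acid-catalysed lactonisation of the γ-hydroxy ester then gives the trans-4,5-disubstituted butyrolactone (a syn aldol corresponds to a trans lactone).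

Step 15
Reactants: 23 (4R)-4-benzyl-3-{[(2S,3R)-2-[(2E,6E)-2,6-bis{[(tert-butyldiphenylsilyl)oxy]methyl}-7-iodohepta-2,6-dien-1-yl]-5-oxooxolan-3-yl]carbonyl}-1,3-oxazolidin-2-one
Product: 24 (2S,3R)-2-[(2E,6E)-2,6-bis{[(tert-butyldiphenylsilyl)oxy]methyl}-7-iodohepta-2,6-dien-1-yl]-5-oxooxolane-3-carboxylic acid
Conditions: LiOH, H2O2, THF/H2O, 0 °C; Na2SO3; HCl to pH 2
Reagents that add atoms: lithium hydroperoxide (from LiOH and H2O2), [Li+].[O-]O
Why: Hydroperoxide cleavage of the N-acyloxazolidinone attacks the exocyclic carbonyl selectively without epimerising C7, and any lactone opened by hydroxide should reclose on acidification.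

Step 16
Reactants: 24 (2S,3R)-2-[(2E,6E)-2,6-bis{[(tert-butyldiphenylsilyl)oxy]methyl}-7-iodohepta-2,6-dien-1-yl]-5-oxooxolane-3-carboxylic acid
Product: 26 (4S,5S)-5-[(2E,6E)-2,6-bis{[(tert-butyldiphenylsilyl)oxy]methyl}-7-iodohepta-2,6-dien-1-yl]-4-(hydroxymethyl)oxolan-2-one, via mixed anhydride 25 (not isolated)
Conditions: i-BuOCOCl, N-methylmorpholine, THF, −15 °C; then NaBH4, H2O, −15 → 0 °C
Reagents that add atoms: none
Why: Mixed-anhydride activation followed by NaBH4 reduction should reduce only the carboxyl group to the C6 alcohol and leave the lactone, both alkenes and the C–I bond alone, which a borane or a palladium-catalysed thioester reduction would not guarantee.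

Step 17
Reactants: 26 (4S,5S)-5-[(2E,6E)-2,6-bis{[(tert-butyldiphenylsilyl)oxy]methyl}-7-iodohepta-2,6-dien-1-yl]-4-(hydroxymethyl)oxolan-2-one
Product: 27 (2S,3R)-2-[(2E,6E)-2,6-bis{[(tert-butyldiphenylsilyl)oxy]methyl}-7-iodohepta-2,6-dien-1-yl]-5-oxooxolane-3-carbaldehyde
Conditions: Dess–Martin periodinane, NaHCO3, CH2Cl2, 0 °C → rt; used directly
Reagents that add atoms: none
Why: Dess–Martin oxidation gives the C6 aldehyde under non-basic conditions that should avoid epimerisation at C7 and β-elimination of the lactone carboxylate, and the trans arrangement is in any case the more stable one.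

Step 18
Reactants: 27 (2S,3R)-2-[(2E,6E)-2,6-bis{[(tert-butyldiphenylsilyl)oxy]methyl}-7-iodohepta-2,6-dien-1-yl]-5-oxooxolane-3-carbaldehyde
Product: 29 (6R,7S,8S)-14,15-bis[(tert-butyldiphenylsilyl)oxy]-6-hydroxy-13-norgermacra-1(10),4-dien-12,8-olide (both ring alkenes ring-cis; CIP 1(10)E,4E), via alkenylchromium dichloride 28 (not isolated)
Conditions: CrCl2 (8 equiv), NiCl2 (0.1 equiv), degassed DMSO/THF, rt, slow addition of 27 to 2 mM; aqueous work-up
Reagents that add atoms: none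
Why: Nozaki–Hiyama–Kishi reaction run intramolecularly: divalent chromium reduces NiCl2 to zerovalent nickel, which inserts into the C5–I bond, the alkenyl group passes with retention of geometry to trivalent chromium (28), and 28 adds to the C6 aldehyde to give the alcohol on aqueous work-up. The closest known reaction type is the nickel/chromium alkenyl iodide–aldehyde macrocyclisation used for medium and large carbocycles. The ten-membered ring closes in a 10-exo-trig mode, favoured because the trans lactone holds the aldehyde (on C7) and the iodide arm (on C8) on neighbouring carbons and both chain alkenes already have the ring-cis geometry. C6 is controlled by C7 within the cyclic transition state and not by an open-chain Felkin arrangement, since C5 is tethered to C8 and must approach gauche to C7–C8 on the H7 side and anti to C7–C11. Of the two aldehyde rotamers that this allows, the one with the chromium-bound oxygen pointing outward over H7 (not inward over C8) should be preferred and leads to 6R. The step also needs chemoselectivity for the aldehyde over the lactone, no epimerisation at C7 and suppression of oligomers, which the neutral, weakly basic organochromium reagent and high dilution should secure.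

Step 19
Reactants: 29 (6R,7S,8S)-14,15-bis[(tert-butyldiphenylsilyl)oxy]-6-hydroxy-13-norgermacra-1(10),4-dien-12,8-olide; 30 dimethylmethyleneiminium iodide (Eschenmoser's salt)
Product: 33 (6R,7S,8S)-14,15-bis[(tert-butyldiphenylsilyl)oxy]-6-hydroxygermacra-1(10),4,11(13)-trien-12,8-olide, via Mannich base 31 (not isolated), via methiodide 32 (not isolated)
Conditions: LiN(i-Pr)2 (3 equiv), THF, −78 °C (29 added to the base); 30, −78 → −20 °C; H2O; MeI, MeOH, rt; NaHCO3 (aq), CH2Cl2, rt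
Reagents that add atoms: none
Why: α-Methylenation of the lactone by a Mannich reaction of the alkoxide–enolate dianion with the iminium salt, N-methylation and E1cB loss of trimethylamine should install C13, the fast double deprotonation keeping the C6 alkoxide from attacking C12.

Step 20
Reactants: 33 (6R,7S,8S)-14,15-bis[(tert-butyldiphenylsilyl)oxy]-6-hydroxygermacra-1(10),4,11(13)-trien-12,8-olide; 34 tigloyl chloride [(E)-2-methylbut-2-enoyl chloride]
Product: 35 (6R,7R,8S)-14,15-bis[(tert-butyldiphenylsilyl)oxy]-6-[(E)-2-methylbut-2-enoyloxy]germacra-1(10),4,11(13)-trien-12,8-olide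
Conditions: Et3N, DMAP (cat.), CH2Cl2, 0 °C → rt
Reagents that add atoms: none
Why: DMAP-catalysed acylation of the secondary allylic C6–OH by the acid chloride should give the tiglate with retention at C6, the E geometry of the acyl group being the stable one.

Step 21
Reactants: 35 (6R,7R,8S)-14,15-bis[(tert-butyldiphenylsilyl)oxy]-6-[(E)-2-methylbut-2-enoyloxy]germacra-1(10),4,11(13)-trien-12,8-olide
Product: 36 (6R,7R,8S)-14,15-dihydroxy-6-[(E)-2-methylbut-2-enoyloxy]germacra-1(10),4,11(13)-trien-12,8-olide (CNP0275462.2)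
Conditions: HF·pyridine, pyridine, THF, 0 °C → rt
Reagents that add atoms: none
Why: Fluoride-mediated desilylation buffered with pyridine should free both primary allylic alcohols without harming the α-methylene lactone or the tiglate, and C15–OH, which is trans to C6 across C4=C5, cannot take over the acyl group.

Compound list

1 | diethyl malonate | CCOC(=O)CC(=O)OCC | starting material
2 | 2-(2-bromoethyl)-1,3-dioxolane | BrCCC1OCCO1 | starting material
3 | diethyl 2-[2-(1,3-dioxolan-2-yl)ethyl]malonate | CCOC(=O)C(CCC1OCCO1)C(=O)OCC | intermediate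
4 | iodoform | IC(I)I | starting material
5 | diethyl 2-(diiodomethyl)-2-[2-(1,3-dioxolan-2-yl)ethyl]malonate | CCOC(=O)C(CCC1OCCO1)(C(I)I)C(=O)OCC | intermediate
6 | (E)-4-(1,3-dioxolan-2-yl)-2-(iodomethylene)butanoic acid | O1CCOC1CC/C(C(=O)O)=C\I | intermediate
7 | (E)-4-(1,3-dioxolan-2-yl)-2-(iodomethylene)butan-1-ol | O1CCOC1CC/C(CO)=C\I | intermediate
8 | tert-butyl{[(E)-4-(1,3-dioxolan-2-yl)-2-(iodomethylene)butyl]oxy}diphenylsilane | O1CCOC1CC/C(CO[Si](c1ccccc1)(c1ccccc1)C(C)(C)C)=C\I | intermediate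
9 | (E)-4-{[(tert-butyldiphenylsilyl)oxy]methyl}-5-iodopent-4-enal | O=CCC/C(CO[Si](c1ccccc1)(c1ccccc1)C(C)(C)C)=C\I | intermediate
10 | triethyl phosphonoacetate | CCOC(=O)CP(=O)(OCC)OCC | starting material
11 | (2-bromoethoxy)(tert-butyl)dimethylsilane | BrCCO[Si](C)(C)C(C)(C)C | starting material
12 | ethyl 4-[(tert-butyldimethylsilyl)oxy]-2-(diethoxyphosphoryl)butanoate | CCOC(=O)C(CCO[Si](C)(C)C(C)(C)C)P(=O)(OCC)OCC | intermediate
13 | ethyl (2E,6E)-2-{2-[(tert-butyldimethylsilyl)oxy]ethyl}-6-{[(tert-butyldiphenylsilyl)oxy]methyl}-7-iodohepta-2,6-dienoate | CCOC(=O)/C(CCO[Si](C)(C)C(C)(C)C)=C/CC/C(CO[Si](c1ccccc1)(c1ccccc1)C(C)(C)C)=C\I | intermediate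
14 | (2E,6E)-2-{2-[(tert-butyldimethylsilyl)oxy]ethyl}-6-{[(tert-butyldiphenylsilyl)oxy]methyl}-7-iodohepta-2,6-dien-1-ol | OC/C(CCO[Si](C)(C)C(C)(C)C)=C/CC/C(CO[Si](c1ccccc1)(c1ccccc1)C(C)(C)C)=C\I | intermediate
15 | (3E,7E)-1-[(tert-butyldimethylsilyl)oxy]-3,7-bis{[(tert-butyldiphenylsilyl)oxy]methyl}-8-iodoocta-3,7-diene | CC(C)(C)[Si](C)(C)OCC/C(CO[Si](c1ccccc1)(c1ccccc1)C(C)(C)C)=C\CC/C(CO[Si](c1ccccc1)(c1ccccc1)C(C)(C)C)=C\I | intermediate
16 | (3E,7E)-3,7-bis{[(tert-butyldiphenylsilyl)oxy]methyl}-8-iodoocta-3,7-dien-1-ol | OCC/C(CO[Si](c1ccccc1)(c1ccccc1)C(C)(C)C)=C\CC/C(CO[Si](c1ccccc1)(c1ccccc1)C(C)(C)C)=C\I | intermediate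
17 | (3E,7E)-3,7-bis{[(tert-butyldiphenylsilyl)oxy]methyl}-8-iodoocta-3,7-dienal | O=CC/C(CO[Si](c1ccccc1)(c1ccccc1)C(C)(C)C)=C\CC/C(CO[Si](c1ccccc1)(c1ccccc1)C(C)(C)C)=C\I | intermediate
18 | (R)-4-benzyl-2-oxazolidinone | O=C1N[C@H](Cc2ccccc2)CO1 | starting material
19 | methyl 4-chloro-4-oxobutanoate | COC(=O)CCC(Cl)=O | starting material
20 | methyl 4-[(4R)-4-benzyl-2-oxo-1,3-oxazolidin-3-yl]-4-oxobutanoate | COC(=O)CCC(=O)N1[C@H](Cc2ccccc2)COC1=O | intermediate
21 | Z-dibutylboron enolate of 20 (O–B cis to the CH2CO2Me group) | CCCCB(CCCC)O/C(=C\CC(=O)OC)N1[C@H](Cc2ccccc2)COC1=O | intermediate (not isolated)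
22 | methyl (3R,4S,6E,10E)-3-{[(4R)-4-benzyl-2-oxo-1,3-oxazolidin-3-yl]carbonyl}-6,10-bis{[(tert-butyldiphenylsilyl)oxy]methyl}-4-hydroxy-11-iodoundeca-6,10-dienoate (syn aldol) | COC(=O)C[C@@H](C(=O)N1[C@H](Cc2ccccc2)COC1=O)[C@@H](O)C/C(CO[Si](c1ccccc1)(c1ccccc1)C(C)(C)C)=C\CC/C(CO[Si](c1ccccc1)(c1ccccc1)C(C)(C)C)=C\I | intermediate (not isolated)
23 | (4R)-4-benzyl-3-{[(2S,3R)-2-[(2E,6E)-2,6-bis{[(tert-butyldiphenylsilyl)oxy]methyl}-7-iodohepta-2,6-dien-1-yl]-5-oxooxolan-3-yl]carbonyl}-1,3-oxazolidin-2-one (trans lactone; 7R,8S) | O=C(N1[C@H](Cc2ccccc2)COC1=O)[C@@H]1CC(=O)O[C@H]1C/C(CO[Si](c1ccccc1)(c1ccccc1)C(C)(C)C)=C\CC/C(CO[Si](c1ccccc1)(c1ccccc1)C(C)(C)C)=C\I | intermediate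
24 | (2S,3R)-2-[(2E,6E)-2,6-bis{[(tert-butyldiphenylsilyl)oxy]methyl}-7-iodohepta-2,6-dien-1-yl]-5-oxooxolane-3-carboxylic acid | OC(=O)[C@@H]1CC(=O)O[C@H]1C/C(CO[Si](c1ccccc1)(c1ccccc1)C(C)(C)C)=C\CC/C(CO[Si](c1ccccc1)(c1ccccc1)C(C)(C)C)=C\I | intermediate
25 | isobutyl carbonic mixed anhydride of 24 | CC(C)COC(=O)OC(=O)[C@@H]1CC(=O)O[C@H]1C/C(CO[Si](c1ccccc1)(c1ccccc1)C(C)(C)C)=C\CC/C(CO[Si](c1ccccc1)(c1ccccc1)C(C)(C)C)=C\I | intermediate (not isolated)
26 | (4S,5S)-5-[(2E,6E)-2,6-bis{[(tert-butyldiphenylsilyl)oxy]methyl}-7-iodohepta-2,6-dien-1-yl]-4-(hydroxymethyl)oxolan-2-one (trans; same configuration as 24) | OC[C@@H]1CC(=O)O[C@H]1C/C(CO[Si](c1ccccc1)(c1ccccc1)C(C)(C)C)=C\CC/C(CO[Si](c1ccccc1)(c1ccccc1)C(C)(C)C)=C\I | intermediate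
27 | (2S,3R)-2-[(2E,6E)-2,6-bis{[(tert-butyldiphenylsilyl)oxy]methyl}-7-iodohepta-2,6-dien-1-yl]-5-oxooxolane-3-carbaldehyde (7R,8S; precursor of the key step) | O=C[C@@H]1CC(=O)O[C@H]1C/C(CO[Si](c1ccccc1)(c1ccccc1)C(C)(C)C)=C\CC/C(CO[Si](c1ccccc1)(c1ccccc1)C(C)(C)C)=C\I | intermediate
28 | C5 alkenylchromium dichloride derived from 27 (trivalent chromium in place of iodine, geometry retained) | O=C[C@@H]1CC(=O)O[C@H]1C/C(CO[Si](c1ccccc1)(c1ccccc1)C(C)(C)C)=C\CC/C(CO[Si](c1ccccc1)(c1ccccc1)C(C)(C)C)=C\[Cr](Cl)Cl | intermediate (not isolated)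
29 | (6R,7S,8S)-14,15-bis[(tert-butyldiphenylsilyl)oxy]-6-hydroxy-13-norgermacra-1(10),4-dien-12,8-olide (ring alkenes ring-cis, CIP E,E; product of the key step) | C1C(=O)O[C@H]2C/C(CO[Si](c3ccccc3)(c3ccccc3)C(C)(C)C)=C\CC/C(CO[Si](c3ccccc3)(c3ccccc3)C(C)(C)C)=C\[C@@H](O)[C@H]12 | intermediate
30 | dimethylmethyleneiminium iodide (Eschenmoser's salt) | C=[N+](C)C.[I-] | starting material
31 | 11-(dimethylaminomethyl) derivative of 29 (C11 epimers) | CN(C)CC1C(=O)O[C@H]2C/C(CO[Si](c3ccccc3)(c3ccccc3)C(C)(C)C)=C\CC/C(CO[Si](c3ccccc3)(c3ccccc3)C(C)(C)C)=C\[C@@H](O)[C@H]12 | intermediate (not isolated)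
32 | trimethylammonium iodide (methiodide) of 31 | [I-].C[N+](C)(C)CC1C(=O)O[C@H]2C/C(CO[Si](c3ccccc3)(c3ccccc3)C(C)(C)C)=C\CC/C(CO[Si](c3ccccc3)(c3ccccc3)C(C)(C)C)=C\[C@@H](O)[C@H]12 | intermediate (not isolated)
33 | (6R,7S,8S)-14,15-bis[(tert-butyldiphenylsilyl)oxy]-6-hydroxygermacra-1(10),4,11(13)-trien-12,8-olide | C=C1C(=O)O[C@H]2C/C(CO[Si](c3ccccc3)(c3ccccc3)C(C)(C)C)=C\CC/C(CO[Si](c3ccccc3)(c3ccccc3)C(C)(C)C)=C\[C@@H](O)[C@H]12 | intermediate
34 | tigloyl chloride, (E)-2-methylbut-2-enoyl chloride | C/C=C(\C)C(Cl)=O | starting material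
35 | (6R,7R,8S)-14,15-bis[(tert-butyldiphenylsilyl)oxy]-6-[(E)-2-methylbut-2-enoyloxy]germacra-1(10),4,11(13)-trien-12,8-olide | C=C1C(=O)O[C@H]2C/C(CO[Si](c3ccccc3)(c3ccccc3)C(C)(C)C)=C\CC/C(CO[Si](c3ccccc3)(c3ccccc3)C(C)(C)C)=C\[C@@H](OC(=O)/C(C)=C/C)[C@H]12 | intermediate
36 | (6R,7R,8S)-14,15-dihydroxy-6-[(E)-2-methylbut-2-enoyloxy]germacra-1(10),4,11(13)-trien-12,8-olide, CNP0275462.2 | C=C1C(=O)O[C@H]2C/C(CO)=C\CC/C(CO)=C\[C@@H](OC(=O)/C(C)=C/C)[C@H]12 | target

Total step count: 21. Longest linear sequence: 19 steps (steps 1–6, 8–12 and 14–21; steps 7 and 13 make the side components 12 and 20).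

Steps most likely to fail

1. Step 18. The ring-closing addition may show poor facial selectivity at C6, so that the 6S alcohol is formed mainly. The fallback corrects C6 after ring closure by substitution instead of by facial control. It sets out from 27, which is cyclised as in step 18 and would then deliver the 6S alcohol F1. A Mitsunobu reaction of this alcohol with chloroacetic acid (PPh3, DIAD, PhMe, 0 °C → rt) should give, with SN2 inversion, the 6R chloroacetate F2. Thiourea (NaHCO3, EtOH, 50 °C) should then remove the chloroacetyl group without touching the lactone, and the route is rejoined at 29.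

2. Step 19. The C6 alkoxide may attack C12 (translactonisation to the 6,12-lactone) before or after enolisation, or C-deprotonation of the dianion may stay incomplete. The fallback masks the hydroxyl and uses a simple lactone monoenolate. It sets out from 29, which with TESOTf and 2,6-lutidine (CH2Cl2, −78 °C) should give the C6 triethylsilyl ether F3. LiN(i-Pr)2 and then 30 (THF, −78 °C) give the Mannich base F4, MeI converts it into the methiodide F5, and NaHCO3 eliminates trimethylamine to the silylated α-methylene lactone F6. PPTS in MeOH at 0 °C should cleave the secondary triethylsilyl ether while the primary tert-butyldiphenylsilyl ethers stay, and the route is rejoined at 33.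

3. Step 8. The α-branched phosphonate may give eroded E/Z selectivity, and the Z-enoate would carry the wrong C1=C10 geometry into the ring. The fallback builds this alkene with a cyclic stabilised ylide and opens the lactone afterwards. It sets out from 9, which with commercial 3-(triphenylphosphoranylidene)oxolan-2-one (PhMe, 60 °C, Wittig reaction) should give the (E)-alkylidene lactone F7. Me3Al and MeNH(OMe)·HCl (CH2Cl2, 0 °C → rt) open it to the hydroxy Weinreb amide F8, and TBSCl with imidazole gives the silyl ether F9. i-Bu2AlH (THF, −78 °C) reduces the amide to the enal F10, and NaBH4 with CeCl3·7H2O (MeOH, 0 °C) gives the allylic alcohol, so that the route is rejoined at 14.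

Further compounds

F1 | step 18 | (6S,7S,8S)-14,15-bis[(tert-butyldiphenylsilyl)oxy]-6-hydroxy-13-norgermacra-1(10),4-dien-12,8-olide (C6 epimer of 29) | C1C(=O)O[C@H]2C/C(CO[Si](c3ccccc3)(c3ccccc3)C(C)(C)C)=C\CC/C(CO[Si](c3ccccc3)(c3ccccc3)C(C)(C)C)=C\[C@H](O)[C@H]12
F2 | step 18 | (6R,7R,8S)-14,15-bis[(tert-butyldiphenylsilyl)oxy]-6-(chloroacetoxy)-13-norgermacra-1(10),4-dien-12,8-olide | C1C(=O)O[C@H]2C/C(CO[Si](c3ccccc3)(c3ccccc3)C(C)(C)C)=C\CC/C(CO[Si](c3ccccc3)(c3ccccc3)C(C)(C)C)=C\[C@@H](OC(=O)CCl)[C@H]12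
F3 | step 19 | (6R,7R,8S)-14,15-bis[(tert-butyldiphenylsilyl)oxy]-6-[(triethylsilyl)oxy]-13-norgermacra-1(10),4-dien-12,8-olide | C1C(=O)O[C@H]2C/C(CO[Si](c3ccccc3)(c3ccccc3)C(C)(C)C)=C\CC/C(CO[Si](c3ccccc3)(c3ccccc3)C(C)(C)C)=C\[C@@H](O[Si](CC)(CC)CC)[C@H]12
F4 | step 19 | 11-(dimethylaminomethyl) derivative of F3 (C11 epimers) | CN(C)CC1C(=O)O[C@H]2C/C(CO[Si](c3ccccc3)(c3ccccc3)C(C)(C)C)=C\CC/C(CO[Si](c3ccccc3)(c3ccccc3)C(C)(C)C)=C\[C@@H](O[Si](CC)(CC)CC)[C@H]12
F5 | step 19 | trimethylammonium iodide (methiodide) of F4 | [I-].C[N+](C)(C)CC1C(=O)O[C@H]2C/C(CO[Si](c3ccccc3)(c3ccccc3)C(C)(C)C)=C\CC/C(CO[Si](c3ccccc3)(c3ccccc3)C(C)(C)C)=C\[C@@H](O[Si](CC)(CC)CC)[C@H]12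
F6 | step 19 | (6R,7R,8S)-14,15-bis[(tert-butyldiphenylsilyl)oxy]-6-[(triethylsilyl)oxy]germacra-1(10),4,11(13)-trien-12,8-olide | C=C1C(=O)O[C@H]2C/C(CO[Si](c3ccccc3)(c3ccccc3)C(C)(C)C)=C\CC/C(CO[Si](c3ccccc3)(c3ccccc3)C(C)(C)C)=C\[C@@H](O[Si](CC)(CC)CC)[C@H]12
F7 | step 8 | (E)-3-[(E)-4-{[(tert-butyldiphenylsilyl)oxy]methyl}-5-iodopent-4-en-1-ylidene]oxolan-2-one | O=C1OCC/C1=C\CC/C(CO[Si](c2ccccc2)(c2ccccc2)C(C)(C)C)=C\I
F8 | step 8 | (2E,6E)-6-{[(tert-butyldiphenylsilyl)oxy]methyl}-2-(2-hydroxyethyl)-7-iodo-N-methoxy-N-methylhepta-2,6-dienamide | CON(C)C(=O)/C(CCO)=C/CC/C(CO[Si](c1ccccc1)(c1ccccc1)C(C)(C)C)=C\I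
F9 | step 8 | (2E,6E)-2-{2-[(tert-butyldimethylsilyl)oxy]ethyl}-6-{[(tert-butyldiphenylsilyl)oxy]methyl}-7-iodo-N-methoxy-N-methylhepta-2,6-dienamide | CON(C)C(=O)/C(CCO[Si](C)(C)C(C)(C)C)=C/CC/C(CO[Si](c1ccccc1)(c1ccccc1)C(C)(C)C)=C\I
F10 | step 8 | (2E,6E)-2-{2-[(tert-butyldimethylsilyl)oxy]ethyl}-6-{[(tert-butyldiphenylsilyl)oxy]methyl}-7-iodohepta-2,6-dienal | O=C/C(CCO[Si](C)(C)C(C)(C)C)=C/CC/C(CO[Si](c1ccccc1)(c1ccccc1)C(C)(C)C)=C\I
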